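## Retrosynthetic overview

1. Kanzonol X (9) ⇐ its 2',4'-bis-TBS ether 8 (fluoride desilylation).
2. 8 ⇐ a 7-hydroxyisoflavylium ion, stored as its neutral 2-methoxy-2H-chromene pseudobase 7. A chiral-phosphoric-acid/Hantzsch-ester double transfer hydrogenation dearomatizes the benzopyrylium ring and sets C3 (R).
3. 7 ⇐ salicylaldehyde 3 + aryl enol ether 6 by acid-catalysed pyrylium annulation (C3–C4 and O1–C2). This is the only ring-forming step: the pyran ring is made at the pyrylium level, then reduced to the chroman.
4. 6 ⇐ 3 by silylation and methoxymethylenation, so both prenyl-resorcinol rings come from the same aldehyde.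
5. 3 ⇐ 2,4-dihydroxybenzaldehyde (1) + prenyl bromide (2).

Assumption: the target SMILES corresponds to (3R). The facial sense of the new key step cannot be predicted with certainty; the enantiomer of TRIP is chosen so that the (3R)-chroman is formed.

## Route

**Step 1**
Reactants: 1, 2,4-dihydroxybenzaldehyde; 2, prenyl bromide
Product: 3, 2,4-dihydroxy-3-(3-methylbut-2-en-1-yl)benzaldehyde
Conditions: 10% aq. KOH (2 equiv), 2 (1.0 equiv), 0 °C → rt, 16 h; acidify; chromatography
Reagents that add atoms: prenyl bromide (2), CC(C)=CCBr
Why: C-alkylation of an ambident resorcinol phenoxide in water favours the doubly activated carbon between the two oxygens (known direct C-prenylation; modest yield, the 5-prenyl and O-prenyl isomers are separated, inputs are cheap); no stereocentre.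

**Step 2**
Reactants: 3
Product: 4, 2,4-bis(tert-butyldimethylsilyloxy)-3-(3-methylbut-2-en-1-yl)benzaldehyde
Conditions: TBSOTf (2.4 equiv), 2,6-lutidine, CH2Cl2, 0 °C → rt
Reagents that add atoms: TBSOTf, CC(C)(C)[Si](C)(C)OS(=O)(=O)C(F)(F)F
Why: Silyl-triflate protection covers both phenols, including the H-bonded, flanked 2-OH; aryl TBS ethers survive the ylide and mild acid, leave with fluoride, and prevent later benzofuran formation from an ortho-OH arylacetaldehyde equivalent.

**Step 3**
Reactants: 4; 5, (methoxymethyl)triphenylphosphonium chloride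
Product: 6, 1-(2-methoxyethenyl)-2,4-bis(tert-butyldimethylsilyloxy)-3-(3-methylbut-2-en-1-yl)benzene (E/Z mixture)
Conditions: 5 (1.5 equiv), KHMDS (1.4 equiv), THF, 0 °C; then 4, 0 °C → rt; Et3N-deactivated silica
Reagents that add atoms: (methoxymethyl)triphenylphosphonium chloride (5), COC[P+](c1ccccc1)(c1ccccc1)c1ccccc1.[Cl-]
Why: Wittig methoxymethylenation gives the enol ether as a stable arylacetaldehyde equivalent carrying the future C2 carbon; alkene geometry is irrelevant and the preformed ylide leaves no excess base to attack the silyl ethers.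

**Step 4**
Reactants: 3 (1.3 equiv); 6 (added slowly)
Product: 7, 3-[2,4-bis(tert-butyldimethylsilyloxy)-3-(3-methylbut-2-en-1-yl)phenyl]-2-methoxy-8-(3-methylbut-2-en-1-yl)-2H-chromen-7-ol (racemic at C2; the methanol pseudobase of the 7-hydroxyisoflavylium ion)
Conditions: CSA (20 mol%), 4 Å MS, CH2Cl2, 0 °C → rt; then Et3N, MeOH; aq. NaHCO3 wash; basic alumina
Reagents that add atoms: methanol, CO (the 2-OMe comes from the enol ether and exchanges with the MeOH quench)
Why: Acid-catalysed benzopyrylium annulation (phenol/enol-ether acetal exchange, intramolecular Prins–aldol closure of C3–C4, dehydration through the p-quinone methide), the enol-ether form of the classical salicylaldehyde + arylacetaldehyde isoflavylium synthesis; catalytic sulfonic acid at rt is mild enough for the prenyl groups and aryl TBS ethers, and the C2 stereocentre is irrelevant.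

**Step 5 (key step)**
Reactants: 7
Product: 8, (3R)-3-[2,4-bis(tert-butyldimethylsilyloxy)-3-(3-methylbut-2-en-1-yl)phenyl]-8-(3-methylbut-2-en-1-yl)chroman-7-ol
Conditions: TRIP (10 mol%, the enantiomer that gives the 3R product), Hantzsch ester (diethyl 2,6-dimethyl-1,4-dihydropyridine-3,5-dicarboxylate, 2.5 equiv), 5 Å MS, toluene, 40 °C, Ar; substrate must be free of CSA
Reagents that add atoms: none (only hydrogen is added; MeOH is lost)
Why: Proposed new method: the phosphoric acid ionizes the acetal to the aromatic 7-hydroxyisoflavylium/chiral phosphate ion pair, Hantzsch ester delivers hydride to C4 or C2 to give a chromene, the regenerated acid protonates C3 face-selectively (or the C3-epimeric cations equilibrate and one is reduced faster), and a second hydride quenches the resulting oxocarbenium/quinone-methide cation to give the (3R)-chroman; the closest known reactions are the phosphoric acid/Hantzsch ester transfer hydrogenation of 3-substituted quinolines (stereocentre set by enantioselective protonation), phosphoric-acid ion pairing of benzopyrylium ions generated from chromene acetals, and the acid-promoted disproportionation of 2H-chromenes to chromans; isolated prenyl alkenes and aryl silyl ethers are inert to these reagents.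

**Step 6**
Reactants: 8
Product: 9, Kanzonol X, (3R)-3-[2,4-dihydroxy-3-(3-methylbut-2-en-1-yl)phenyl]-8-(3-methylbut-2-en-1-yl)chroman-7-ol
Conditions: TBAF (2.5 equiv), AcOH (2.5 equiv), THF, 0 °C, Ar
Reagents that add atoms: none
Why: Buffered fluoride cleavage of the aryl silyl ethers is non-acidic, so no prenyl-to-chroman cyclization occurs, and the non-acidic C3 stereocentre is untouched.

## Compound list

1 | 2,4-dihydroxybenzaldehyde | O=Cc1ccc(O)cc1O | starting material
2 | prenyl bromide (1-bromo-3-methylbut-2-ene) | CC(C)=CCBr | starting material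
3 | 2,4-dihydroxy-3-prenylbenzaldehyde | O=Cc1ccc(O)c(CC=C(C)C)c1O | intermediate
4 | 2,4-bis(TBSO)-3-prenylbenzaldehyde | O=Cc1ccc(O[Si](C)(C)C(C)(C)C)c(CC=C(C)C)c1O[Si](C)(C)C(C)(C)C | intermediate
5 | (methoxymethyl)triphenylphosphonium chloride | COC[P+](c1ccccc1)(c1ccccc1)c1ccccc1.[Cl-] | starting material
6 | 1-(2-methoxyethenyl)-2,4-bis(TBSO)-3-prenylbenzene (E/Z) | COC=Cc1ccc(O[Si](C)(C)C(C)(C)C)c(CC=C(C)C)c1O[Si](C)(C)C(C)(C)C | intermediate
7 | 3-[2,4-bis(TBSO)-3-prenylphenyl]-2-methoxy-8-prenyl-2H-chromen-7-ol (racemic at C2) | COC1Oc2c(CC=C(C)C)c(O)ccc2C=C1c1ccc(O[Si](C)(C)C(C)(C)C)c(CC=C(C)C)c1O[Si](C)(C)C(C)(C)C | intermediate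
8 | (3R)-3-[2,4-bis(TBSO)-3-prenylphenyl]-8-prenylchroman-7-ol | CC(C)=CCc1c(O[Si](C)(C)C(C)(C)C)ccc([C@@H]2COc3c(ccc(O)c3CC=C(C)C)C2)c1O[Si](C)(C)C(C)(C)C | intermediate
9 | Kanzonol X | CC(C)=CCc1c(O)ccc([C@@H]2COc3c(ccc(O)c3CC=C(C)C)C2)c1O | target

## Summary

Total step count: 6. Longest linear sequence: 6 (1 → 3 → 4 → 6 → 7 → 8 → 9; aldehyde 3 is used a second time as the A-ring partner in Step 4).

Steps most likely to fail:

1. **Step 5** — low ee from competing protonation/hydride pathways, or stalling at the chromene stage. Fallback: remove the TBS groups before the reduction, so that C3 is set by phosphoric-acid-controlled hydride transfer to a B-ring ortho-quinone methide (free 2'-OH hydrogen-bonded to the phosphate, the mode precedented for o-hydroxy-1,1-disubstituted styrenes); this changes the stereo-determining event from protonation to hydride delivery.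
2. **Step 4** — enol-ether oligomerization, over-addition to the pyrylium, or acid-induced prenyl cyclization. Fallback: hydrolyse and oxidize 6 to the arylacetic acid, run a Perkin–Oglialoro condensation with 3 (Ac2O/Et3N) to the 3-arylcoumarin, reduce with DIBAL-H to the 2H-chromen-2-ol, and feed that pseudobase into the same key step; this avoids acid altogether.
3. **Step 1** — low yield and regioisomers in the direct C-prenylation. Fallback: directed ortho-metalation from resorcinol bis-MOM ether (n-BuLi then prenyl bromide; n-BuLi/TMEDA then DMF), which gives the 2,4-bis(MOM)-3-prenylbenzaldehyde regiospecifically; MOM then replaces TBS on the B ring, and the A-ring partner is obtained by MOM removal.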